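The earlier runs and the new flask stem from a simulated flask with constants of no real substance; noise was put on by code.

The slowness of a solid shows in a share that is read as what it is, a mean over everything captured so far.

| flask | substrate | gas | solid second nucleophile | remark | time |
|---|---|---|---|---|---|
| green | 10 mM | 2 mM (held) | 0.50 equiv | the very flask that is asked about, followed so far |  |
| violet | 20 mM | 2 mM (held) | 0.50 equiv | run made earlier |  |
| flask | 10 mM | 2.0 mM (held) | 0.500 equiv |  | 8.0 d |

| run | time / d | target / % | other capture product / % |
|---|---|---|---|
| green | 0.125 | 59.3 | 14.0 |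
| green | 0.333 | 76.2 | 20.5 |
| green | 0.625 | 78.9 | 21.2 |
| green | 1.04 | 76.4 | 20.1 |
| green | 1.67 | 77.2 | 20.3 |
| green | 2.08 | 77.9 | 21.1 |
| green | 2.50 | 75.9 | 20.6 |
| violet | 0.417 | 76.2 | 20.0 |
| violet | 1.25 | 75.9 | 20.9 |
| violet | 2.50 | 75.7 | 22.1 |
| violet | 3.00 | 76.0 | 19.0 |
| violet | 5.00 | 75.4 | 20.3 |
| violet | 6.00 | 76.7 | 18.7 |
| violet | 8.00 | 75.2 | 21.5 |

(each reading ± 1 percentage point)

- share of target in target plus other capture product at 15 min
- share of target in target plus other capture product at 8.0 d

- at the start none of the gas is in solution
- at the start none of the solid second nucleophile is in solution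

The target share looked flat in green, and in violet, with twice the substrate and solid, it looked the same, yet two numbers in green did not seem to go together: target held 80.9% of the capture up to 0.125 d, and from 0.625 d on the means of 77.3% and 20.7% gave 78.9%, so by these readings the part captured after the first one held 72.9%.

I wrote x for the ratio of other capture product to target (a selectivity), 0.236 up to the first reading and 0.371 after it, and supposed that x climbed exponentially to that late value as the solid dissolved. Taking capture as even over a window T, the mean falls short by the fraction τ/T, which gave 65.4 min for τ, the time by which the rising ratio trails one standing at its late value from the start; the term dropped, e^(−T/τ), was 0.0638. At 15 min the curve is nearly straight, so I took its mean as half its end value, x = 0.0380, a share of 96.3%; for 8.0 d I kept 78.9%, violet reading flat to 8.00 d.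

The forecast gave 87% (79% to 96%) at 15 min, lower than my figure, and 79% (77.5% to 80.5%) at 8.0 d, the first reading “hinting that the solid dissolves slowly”.

The flask gave 94.1% at 15 min and 78.5% at 8.0 d.

    gas ⇌ first nucleophile, rate k1*(csat - [first nucleophile]) (kL = 0.390 min⁻¹)
    substrate + target → side product (k = 0.0360 M⁻¹ min⁻¹)
    substrate → intermediate (k = 0.0100 min⁻¹)
    solid second nucleophile ⇌ second nucleophile, rate k4*(cs4 - [second nucleophile]) while solid is left; crystals form when [second nucleophile] > cs4 (solubility = 3.70 mM, k = 0.0160 min⁻¹)
    second nucleophile + intermediate → other capture product (k = 2.40 M⁻¹ min⁻¹)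
    first nucleophile + intermediate → target (k = 11.0 M⁻¹ min⁻¹)

In the flask, at 0.0475 d, 1.05 lags in, substrate was passing into intermediate with a half-life of 1.2 h while second nucleophile was made 2.21 times faster than it was used up, each step taken net. By 0.800 d, 17.6 lags, substrate stood at 0%, target at 76.9% and other capture product at 21.1%, as they did at 8.00 d.

For the neighbour with 2.5 mM of substrate I carried τ and the late x of green unchanged, as a supposition, which gives 96.3% at 15 min and 78.9% at 8.0 d; computed, that neighbour gave 94.2% at 15 min and 89.2% at 8.0 d.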